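Ring A is the dimethoxyarene (C1 carries the ethano bridge, C2 the benzylic CH2, C3 and C5 the OMe groups), ring B is 4-hydroxyphenyl and ring C is 3-hydroxyphenyl. The target comes from the bis(benzyl ether) diaryl ketone A–C(=O)–B by one global hydrogenolysis.
The ketone is cut into three pieces joined in one flask: 4-(benzyloxy)phenyllithium, 3,5-dimethoxybenzocyclobutenone and 3-(benzyloxy)benzyl bromide. 1,2-Addition first makes the bond from the future diarylmethane carbon to the ipso carbon of ring B. The alkoxide then opens the four-membered ring, and the freed CH2 takes up the benzyl bromide to form the CH2–CH2 bond of the bridge.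
Enabling feature: the diarylmethane carbon and the first bridge carbon sit on the neighbouring atoms C2 and C1 of ring A. A temporary C–C bond between them gives a benzocyclobutenone, which is both a strained, non-enolisable carbonyl for the aryl addition and a spring-loaded latent benzylic carbanion for the bridge.
The benzocyclobutenone comes from a [2+2] cycloaddition of 3,5-dimethoxybenzyne with ketene diethyl acetal, in which the C3–OMe next to the aryne bond places the carbonyl carbon on C2.
Ring order: rings A, B and C are bought. The only ring made is the temporary cyclobutene (step 1), and it is opened again in step 2.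
Key step: step 2

Remark: the target has no stereocentre and no double-bond geometry, so no stereochemistry has to be carried through. Organolithium species are drawn as covalent monomers.

Step 1
Reactants: 1 1-bromo-3,5-dimethoxybenzene; 2 1,1-diethoxyethene (ketene diethyl acetal)
Product: 5 3,5-dimethoxybicyclo[4.2.0]octa-1,3,5-trien-7-one (4,6-dimethoxybenzocyclobutenone), via 3,5-dimethoxybenzyne 3 (not isolated), via diethyl acetal 4 (not isolated)
Conditions: NaNH2, THF, reflux; then 1 M aq HCl, THF, rt
Reagents that add atoms: water, O
Why: Aryne–ketene acetal [2+2] cycloaddition: loss of HBr across C1–C2 of 1 should give 3, the nucleophilic CH2 of 2 should attack the aryne carbon remote from OMe so that the aryl anion develops next to the inductively withdrawing OMe and closes on the dialkoxycarbenium carbon, and acid hydrolysis of 4 should unmask the ketone on the ring carbon adjacent to OMe.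

Step 2
Reactants: 5 3,5-dimethoxybicyclo[4.2.0]octa-1,3,5-trien-7-one; 6 1-(benzyloxy)-4-bromobenzene; 7 1-(benzyloxy)-3-(bromomethyl)benzene
Product: 11 [4-(benzyloxy)phenyl](2-{2-[3-(benzyloxy)phenyl]ethyl}-4,6-dimethoxyphenyl)methanone, via aryllithium 8 (not isolated), via benzocyclobutenoxide 9 (not isolated), via oxido-o-quinodimethane 10 (not isolated)
Conditions: 6, n-BuLi, THF, −78 °C; add 5, −78 °C; add 7, DMPU, −78 °C → rt
Reagents that add atoms: none
Why: Proposed new method: 8 should add 1,2 to the strained carbonyl of 5, which cannot be enolised without forming a benzocyclobutadiene, and thereby make the bond between the future diarylmethane carbon and the ipso carbon of ring B; on warming, alkoxide 9 should open its C7–C8 bond by an oxyanion-accelerated conrotatory 4π electrocyclic reaction with O⁻ turning outward, and the resulting α-oxido-o-quinodimethane 10, which is the extended enolate of an o-methylbenzophenone, should displace bromide from 7 (SN2) with its exocyclic CH2 and so lay the CH2–CH2 bridge. The closest known reaction types are the low-temperature ring opening of lithium benzocyclobutenoxides with capture of the methylene terminus by aldehydes, nitriles or dienophiles, and the lateral benzylation of o-toluate anions; what is new is an alkyl halide as third component directly after an aryllithium addition. No ring is closed: the temporary four-membered ring is opened, its strain paying for the brief loss of aromaticity of ring A, which C-alkylation restores. The one new stereocentre (C7 of 9) forms as a racemate and vanishes in 10, and the enolate geometry of 10 does not reach the achiral product. Site selectivity at the ambident anion is secured by ring A itself, since only reaction at the CH2 terminus rearomatises it, whereas O-alkylation or attack through a ring carbon would leave it dearomatised. Chemoselectivity among the three components rests on order of addition and sterics: 8 is used up at −78 °C before 7 enters, the tertiary alkoxide 9 next to the C5 methoxy group is too hindered for O-benzylation, 1-bromobutane is a much poorer electrophile than benzylic 7, and the di-ortho-substituted carbonyl of 11 should resist attack by remaining 10.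

Step 3
Reactants: 11 [4-(benzyloxy)phenyl](2-{2-[3-(benzyloxy)phenyl]ethyl}-4,6-dimethoxyphenyl)methanone
Product: 12 gymconopin D, 3-{2-[2-(4-hydroxybenzyl)-3,5-dimethoxyphenyl]ethyl}phenol
Conditions: H2 (4 bar), 10% Pd/C, AcOH–EtOAc, cat. HCl, 40 °C
Reagents that add atoms: none
Why: Catalytic hydrogenolysis: both O-benzyl ethers should cleave, and the diaryl ketone should be hydrogenated to a benzhydrol whose C–O bond, doubly benzylic and activated by the ortho/para methoxy and para hydroxy groups, should be hydrogenolysed to CH2 under the acidic conditions, while the aryl methyl ethers are inert.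

Compound list
1 | 1-bromo-3,5-dimethoxybenzene | COc1cc(Br)cc(OC)c1 | starting material
2 | 1,1-diethoxyethene (ketene diethyl acetal) | C=C(OCC)OCC | starting material
3 | 3,5-dimethoxybenzyne (1,2-didehydro-3,5-dimethoxybenzene) | COC1=CC(OC)=CC#C1 | intermediate
4 | 7,7-diethoxy-3,5-dimethoxybicyclo[4.2.0]octa-1,3,5-triene | CCOC1(OCC)Cc2cc(OC)cc(OC)c21 | intermediate
5 | 3,5-dimethoxybicyclo[4.2.0]octa-1,3,5-trien-7-one | COc1cc2c(c(OC)c1)C(=O)C2 | intermediate
6 | 1-(benzyloxy)-4-bromobenzene | Brc1ccc(OCc2ccccc2)cc1 | starting material
7 | 1-(benzyloxy)-3-(bromomethyl)benzene | BrCc1cccc(OCc2ccccc2)c1 | starting material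
8 | [4-(benzyloxy)phenyl]lithium | [Li]c1ccc(OCc2ccccc2)cc1 | intermediate
9 | lithium 7-[4-(benzyloxy)phenyl]-3,5-dimethoxybicyclo[4.2.0]octa-1,3,5-trien-7-olate (racemic) | [Li]OC1(c2ccc(OCc3ccccc3)cc2)Cc2cc(OC)cc(OC)c21 | intermediate
10 | lithium (Z)-[4-(benzyloxy)phenyl](2,4-dimethoxy-6-methylidenecyclohexa-2,4-dien-1-ylidene)methanolate (O outward, aryl toward the CH2 terminus) | [Li]O/C(c1ccc(OCc2ccccc2)cc1)=C1/C(=C)C=C(OC)C=C1OC | intermediate
11 | [4-(benzyloxy)phenyl](2-{2-[3-(benzyloxy)phenyl]ethyl}-4,6-dimethoxyphenyl)methanone | COc1cc(CCc2cccc(OCc3ccccc3)c2)c(C(=O)c2ccc(OCc3ccccc3)cc2)c(OC)c1 | intermediate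
12 | gymconopin D, 3-{2-[2-(4-hydroxybenzyl)-3,5-dimethoxyphenyl]ethyl}phenol | COc1cc(CCc2cccc(O)c2)c(Cc2ccc(O)cc2)c(OC)c1 | target

Total step count: 3
Longest linear sequence: 3 steps (1 → 5 → 11 → 12)

Steps most likely to fail

Step 2 (labelled step).
- **What may go wrong:** Alkoxide 9 may open slowly or in the wrong direction, by aryl-anion-type cleavage next to the methoxy group. Proton exchange between 10 and the product may lead to over-alkylation. Electron transfer from 10 to 7 with Wurtz-type dimerisation may outrun C-benzylation.
- **Fallback:** This uses known chemistry, with a six-membered lactone instead of the four-membered ketone as the temporary ring. It sets out from 8, made from 6 as in step 2.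
- **Lactone:** Commercial methyl 2,4-dimethoxy-6-methylbenzoate (COC(=O)c1c(C)cc(OC)cc1OC) is laterally lithiated (LDA, THF, −78 °C) and added to commercial 3-(benzyloxy)benzaldehyde (O=Cc1cccc(OCc2ccccc2)c1). The alkoxide should lactonise on warming to racemic 3-[3-(benzyloxy)phenyl]-6,8-dimethoxyisochroman-1-one F1.
- **Aryl addition:** 8 is transmetallated with CeCl3 to suppress deprotonation at C4 and β-elimination. It should add once to the lactone carbonyl (THF, −78 °C) and make the same aryl–carbon bond. The product is 1-[4-(benzyloxy)phenyl]-3-[3-(benzyloxy)phenyl]-6,8-dimethoxyisochroman-1-ol F2, a lactol in equilibrium with its open hydroxy ketone whose stereocentres are irrelevant.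
- **Return to the route:** Acidic hydrogenolysis (H2, Pd/C, AcOH, cat. acid) should remove the C1–OH, both benzylic ring C–O bonds and both benzyl ethers. The fallback comes back to the route at 12.

Step 1.
- **What may go wrong:** Amination of aryne 3 by amide or ammonia, and base-induced decay of the ketene acetal, may outrun the [2+2] cycloaddition.
- **Fallback:** It sets out from 1. Aryne 3 is generated with the non-nucleophilic base LiTMP (THF, −78 °C) in the presence of lithium ethenolate, prepared beforehand by cycloreversion of THF with n-BuLi.
- **Cycloaddition:** This anionic two-carbon partner, at the alcohol oxidation level, should add with the same regiochemistry, and the aryl anion should close on the aldehyde carbon. After a cold quench this should give racemic 3,5-dimethoxybicyclo[4.2.0]octa-1,3,5-trien-7-ol F3.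
- **Return to the route:** Oxidation with Dess–Martin periodinane (CH2Cl2, rt) comes back to the route at 5.

Step 3.
- **What may go wrong:** Carbonyl reduction may stall after debenzylation. The freed 4-hydroxybenzoyl unit is a vinylogous acid, and the carbonyl is shielded by two ortho substituents.
- **Fallback:** It sets out from 11 and replaces surface hydrogenation of the carbonyl by ionic hydrogenation. Et3SiH and TFA in CH2Cl2 (0 °C → rt) should reduce the protonated, strongly stabilised diaryl carbonyl through the benzhydryl cation to 1-{2-[3-(benzyloxy)phenyl]ethyl}-2-[4-(benzyloxy)benzyl]-3,5-dimethoxybenzene F4.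
- **Return to the route:** Neutral debenzylation (H2, 1 atm, Pd/C, EtOAc–MeOH, rt) comes back to the route at 12.

Further compounds
F1 | step 2 | 3-[3-(benzyloxy)phenyl]-6,8-dimethoxyisochroman-1-one (racemic) | COc1cc2c(c(OC)c1)C(=O)OC(c1cccc(OCc3ccccc3)c1)C2
F2 | step 2 | 1-[4-(benzyloxy)phenyl]-3-[3-(benzyloxy)phenyl]-6,8-dimethoxyisochroman-1-ol (racemic, mixture of diastereomers) | COc1cc2c(c(OC)c1)C(O)(c1ccc(OCc3ccccc3)cc1)OC(c1cccc(OCc3ccccc3)c1)C2
F3 | step 1 | 3,5-dimethoxybicyclo[4.2.0]octa-1,3,5-trien-7-ol (racemic) | COc1cc2c(c(OC)c1)C(O)C2
F4 | step 3 | 1-{2-[3-(benzyloxy)phenyl]ethyl}-2-[4-(benzyloxy)benzyl]-3,5-dimethoxybenzene | COc1cc(CCc2cccc(OCc3ccccc3)c2)c(Cc2ccc(OCc3ccccc3)cc2)c(OC)c1
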